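**Retrosynthetic overview**
1. Target 17 comes from 16 by one global hydrogenolysis (five benzyl ethers and one diphenylmethylene ketal); the galloyl ester sits on ring B from step 2 onwards.
2. Ring C, the only ring that is built, is closed from the syn-(1S,2S) diol 15 by an intramolecular Mitsunobu etherification that forms O1–C2 with inversion (2,3-trans).
3. Diol 15 comes from the α-hydroxy ketone 14 by catalyst-controlled transfer hydrogenation.
4. Key C2–C3 bond: an enantioselective carbene-catalysed crossed benzoin in which the ring B aldehyde 5 reacts as an acyl anion (Breslow intermediate) with the ring A arylacetaldehyde, used as its lactol 13; two aldehyde carbons are joined and C3 is set.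
5. Aldehyde 5 comes from gallaldehyde 1 (ketal, then galloylation); lactol 13 comes from 3,5-bis(benzyloxy)phenol 6 (O-allylation, Claisen, oxidative cleavage). Rings A, B and the galloyl ring are bought.

Assumption: both antipodes of the aminoindanol-derived triazolium salt can be bought and the one that gives the 2S ketol in step 6 is used (written below as the (5aR,10bS) salt, to be confirmed on the first run); 4 and 6 are purchased.

**Route**

Step 1
Reactants: 1 3,4,5-trihydroxybenzaldehyde; 2 dichlorodiphenylmethane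
Product: 3 7-hydroxy-2,2-diphenyl-1,3-benzodioxole-5-carbaldehyde
Conditions: Ph2CCl2 (1.2 equiv), Ph2O, 175 °C, 30 min
Reagents that add atoms: dichlorodiphenylmethane (2), ClC(Cl)(c1ccccc1)c1ccccc1
Why: Ketalisation of a catechol (diphenylmethylene acetal formation by double substitution): only two neighbouring hydroxyls can bridge the CPh2 carbon and the 3,4- and 4,5-pairs are equivalent by symmetry, so one ketal forms and one meta hydroxyl stays free.

Step 2
Reactants: 3 7-hydroxy-2,2-diphenyl-1,3-benzodioxole-5-carbaldehyde; 4 3,4,5-tris(benzyloxy)benzoyl chloride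
Product: 5 6-formyl-2,2-diphenyl-1,3-benzodioxol-4-yl 3,4,5-tris(benzyloxy)benzoate
Conditions: K2CO3, DMAP (5 mol %), MeCN, 0 °C → rt
Reagents that add atoms: 3,4,5-tris(benzyloxy)benzoyl chloride (4), O=C(Cl)c1cc(OCc2ccccc2)c(OCc2ccccc2)c(OCc2ccccc2)c1
Why: O-acylation of the phenoxide (Schotten–Baumann-type esterification with DMAP catalysis) puts the protected galloyl group on the only free hydroxyl, which becomes O-3' of ring B.

Step 3
Reactants: 6 3,5-bis(benzyloxy)phenol; 7 allyl bromide
Product: 8 1-(allyloxy)-3,5-bis(benzyloxy)benzene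
Conditions: allyl bromide, K2CO3, acetone, reflux
Reagents that add atoms: allyl bromide (7), C=CCBr
Why: Williamson ether synthesis on the phenoxide installs the allyl group needed for the Claisen shift.

Step 4
Reactants: 8 1-(allyloxy)-3,5-bis(benzyloxy)benzene
Product: 10 2-allyl-3,5-bis(benzyloxy)phenol, via Claisen dienone 9 (not isolated)
Conditions: PhNEt2, 200 °C, N2
Reagents that add atoms: none
Why: Aromatic Claisen rearrangement ([3,3]-sigmatropic shift) to either of the two equivalent ortho positions followed by enolisation of the dienone places the three-carbon chain next to the hydroxyl that becomes O1.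

Step 5
Reactants: 10 2-allyl-3,5-bis(benzyloxy)phenol
Product: 13 4,6-bis(benzyloxy)-2,3-dihydro-1-benzofuran-2-ol, via vicinal diol 11 (not isolated), via hydroxy aldehyde 12 (not isolated)
Conditions: OsO4 (2 mol %), NaIO4 (4 equiv), 2,6-lutidine, dioxane/H2O 3:1, rt
Reagents that add atoms: osmium tetroxide, O=[Os](=O)(=O)=O (source of the new oxygen; turned over by sodium periodate, [Na+].[O-]I(=O)(=O)=O)
Why: Lemieux–Johnson oxidative cleavage (dihydroxylation, then periodate glycol cleavage) removes the terminal carbon and the arylacetaldehyde is trapped by the ortho phenol as a five-membered lactol, which masks both the phenol and the enolisable aldehyde; the hemiacetal centre is racemic and is lost in step 6.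

Step 6
Reactants: 5 6-formyl-2,2-diphenyl-1,3-benzodioxol-4-yl 3,4,5-tris(benzyloxy)benzoate; 13 4,6-bis(benzyloxy)-2,3-dihydro-1-benzofuran-2-ol (1.3 equiv, reacts through its open form 12)
Product: 14 6-{(2S)-3-[2,4-bis(benzyloxy)-6-hydroxyphenyl]-2-hydroxypropanoyl}-2,2-diphenyl-1,3-benzodioxol-4-yl 3,4,5-tris(benzyloxy)benzoate
Conditions: (5aR,10bS)-2-phenyl-5a,10b-dihydro-4H,6H-indeno[2,1-b][1,2,4]triazolo[4,3-d][1,4]oxazin-2-ium tetrafluoroborate (10 mol %), K2CO3 (10 mol %), THF (0.5 M), rt, stopped when 5 is consumed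
Reagents that add atoms: none
Why: Proposed new method: in this carbene-catalysed crossed benzoin the triazolylidene adds to the unhindered, electron-rich ring B aldehyde (a good acyl donor but a poor acceptor) to give the Breslow intermediate, an acyl anion at C2, which attacks one enantiotopic face of the more electrophilic aliphatic aldehyde that the lactol releases at low concentration inside the chiral aminoindanol pocket and so sets C3 as S, the closest known reactions being the enantioselective triazolium-catalysed benzoin condensation of aryl aldehydes and the crossed acyloin coupling of aryl aldehydes with acetaldehyde or formaldehyde.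

Step 7
Reactants: 14 the (2S)-α-hydroxy ketone
Product: 15 6-{(1S,2S)-3-[2,4-bis(benzyloxy)-6-hydroxyphenyl]-1,2-dihydroxypropyl}-2,2-diphenyl-1,3-benzodioxol-4-yl 3,4,5-tris(benzyloxy)benzoate
Conditions: RuCl[(R,R)-TsDPEN](p-cymene) (2 mol %), HCO2H/Et3N 5:2, EtOAc, 25 °C
Reagents that add atoms: none
Why: Noyori–Ikariya asymmetric transfer hydrogenation of the aryl ketone is catalyst-controlled, the (R,R)-complex setting the benzylic carbinol as 1S (matched with the 2S carbinol, as in the reduction of benzoin to the chiral hydrobenzoin) to give the syn diol, while any (R)-ketol carried over from step 6 ends as the anti diastereomer and is removed by chromatography.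

Step 8
Reactants: 15 the syn-(1S,2S) diol
Product: 16 6-[(2R,3S)-5,7-bis(benzyloxy)-3-hydroxy-3,4-dihydro-2H-chromen-2-yl]-2,2-diphenyl-1,3-benzodioxol-4-yl 3,4,5-tris(benzyloxy)benzoate
Conditions: PPh3 (1.5 equiv), DIAD (1.5 equiv), THF (0.02 M), 0 °C → rt
Reagents that add atoms: none
Why: Intramolecular Mitsunobu etherification: the phenol is the only acidic pronucleophile and displaces the activated benzylic oxyphosphonium in a six-membered SN2 closure with inversion, so 1S becomes 2R and ring C forms 2,3-trans while C3 is untouched.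

Step 9
Reactants: 16 the protected flavan-3-ol
Product: 17 gallocatechin 3'-O-gallate, 2,3-dihydroxy-5-[(2R,3S)-3,5,7-trihydroxy-3,4-dihydro-2H-chromen-2-yl]phenyl 3,4,5-trihydroxybenzoate
Conditions: H2 (1 atm), 20% Pd(OH)2/C, THF/MeOH 1:1, rt
Reagents that add atoms: none
Why: Catalytic hydrogenolysis cleaves the five benzyl ethers and the diphenylmethylene ketal, whereas the aryl gallate ester and the cyclic O1–C2 ether are expected to survive these neutral conditions as they do in debenzylations of catechin gallates, and no stereocenter is touched.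

**Compound list**
1 | 3,4,5-trihydroxybenzaldehyde | O=Cc1cc(O)c(O)c(O)c1 | starting material
2 | dichlorodiphenylmethane | ClC(Cl)(c1ccccc1)c1ccccc1 | starting material
3 | 7-hydroxy-2,2-diphenyl-1,3-benzodioxole-5-carbaldehyde | O=Cc1cc(O)c2OC(c3ccccc3)(c3ccccc3)Oc2c1 | intermediate
4 | 3,4,5-tris(benzyloxy)benzoyl chloride | O=C(Cl)c1cc(OCc2ccccc2)c(OCc2ccccc2)c(OCc2ccccc2)c1 | starting material
5 | 6-formyl-2,2-diphenyl-1,3-benzodioxol-4-yl 3,4,5-tris(benzyloxy)benzoate | O=Cc1cc(OC(=O)c3cc(OCc4ccccc4)c(OCc4ccccc4)c(OCc4ccccc4)c3)c2OC(c3ccccc3)(c3ccccc3)Oc2c1 | intermediate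
6 | 3,5-bis(benzyloxy)phenol | Oc1cc(OCc2ccccc2)cc(OCc2ccccc2)c1 | starting material
7 | allyl bromide | C=CCBr | starting material
8 | 1-(allyloxy)-3,5-bis(benzyloxy)benzene | C=CCOc1cc(OCc2ccccc2)cc(OCc2ccccc2)c1 | intermediate
9 | 6-allyl-3,5-bis(benzyloxy)cyclohexa-2,4-dien-1-one, Claisen dienone, racemic (not isolated) | O=C1C=C(OCc2ccccc2)C=C(OCc2ccccc2)C1CC=C | intermediate
10 | 2-allyl-3,5-bis(benzyloxy)phenol | C=CCc1c(O)cc(OCc2ccccc2)cc1OCc1ccccc1 | intermediate
11 | 3-[2,4-bis(benzyloxy)-6-hydroxyphenyl]propane-1,2-diol, racemic (not isolated) | OCC(O)Cc1c(O)cc(OCc2ccccc2)cc1OCc1ccccc1 | intermediate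
12 | [2,4-bis(benzyloxy)-6-hydroxyphenyl]acetaldehyde, open form of 13 (not isolated) | O=CCc1c(O)cc(OCc2ccccc2)cc1OCc1ccccc1 | intermediate
13 | 4,6-bis(benzyloxy)-2,3-dihydro-1-benzofuran-2-ol, racemic lactol | OC1Cc2c(OCc3ccccc3)cc(OCc3ccccc3)cc2O1 | intermediate
14 | 6-{(2S)-3-[2,4-bis(benzyloxy)-6-hydroxyphenyl]-2-hydroxypropanoyl}-2,2-diphenyl-1,3-benzodioxol-4-yl 3,4,5-tris(benzyloxy)benzoate | O=C([C@@H](O)Cc1c(O)cc(OCc2ccccc2)cc1OCc1ccccc1)c1cc(OC(=O)c2cc(OCc3ccccc3)c(OCc3ccccc3)c(OCc3ccccc3)c2)c2OC(c3ccccc3)(c3ccccc3)Oc2c1 | intermediate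
15 | 6-{(1S,2S)-3-[2,4-bis(benzyloxy)-6-hydroxyphenyl]-1,2-dihydroxypropyl}-2,2-diphenyl-1,3-benzodioxol-4-yl 3,4,5-tris(benzyloxy)benzoate | O[C@H]([C@@H](O)Cc1c(O)cc(OCc2ccccc2)cc1OCc1ccccc1)c1cc(OC(=O)c2cc(OCc3ccccc3)c(OCc3ccccc3)c(OCc3ccccc3)c2)c2OC(c3ccccc3)(c3ccccc3)Oc2c1 | intermediate
16 | 6-[(2R,3S)-5,7-bis(benzyloxy)-3-hydroxy-3,4-dihydro-2H-chromen-2-yl]-2,2-diphenyl-1,3-benzodioxol-4-yl 3,4,5-tris(benzyloxy)benzoate | O=C(Oc1cc([C@H]2Oc3cc(OCc4ccccc4)cc(OCc4ccccc4)c3C[C@@H]2O)cc2OC(c3ccccc3)(c3ccccc3)Oc12)c1cc(OCc2ccccc2)c(OCc2ccccc2)c(OCc2ccccc2)c1 | intermediate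
17 | gallocatechin 3'-O-gallate, (2R,3S) | O=C(Oc1cc([C@H]2Oc3cc(O)cc(O)c3C[C@@H]2O)cc(O)c1O)c1cc(O)c(O)c(O)c1 | target

**Step count and risks**

Total: 9 steps. Longest linear sequence: 7 steps (steps 3 to 9, from 6 to 17).

The step most likely to fail is step 6. Homo-benzoin of 5, the reversed ketol regiochemistry, or a low enantiomeric excess are all possible. The fallback sets out from 5 and 13 and moves the enantio-determining event from the C–C bond formation to the reduction. An achiral crossed acyloin under equilibrating conditions (3-benzyl-5-(2-hydroxyethyl)-4-methylthiazolium chloride, Et3N, EtOH, 60 °C), where the conjugated aryl ketone is the favoured isomer, gives the racemic ketol F1. The transfer hydrogenation of step 7 with RuCl[(R,R)-TsDPEN](p-cymene) then imposes 1S on both enantiomers, so that the (S)-half gives 15 and the (R)-half gives the anti-(1S,2R) diol F2. The two diastereomers are separated by chromatography and the route is rejoined at 15, at the cost of half the material.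

The second is step 8. The Mitsunobu closure can leak to a five-membered dihydrobenzofuran (attack at C3) or to an epoxide (which would give the cis isomer). The fallback sets out from 15 and uses neighbouring-group chemistry instead of phosphonium activation. HC(OEt)3 with PPTS in 1,2-dichloroethane at 60 °C forms the cyclic orthoformate F5, which ionises to the dioxolanylium ion and is opened by the phenol at the benzylic carbon with inversion to give the trans 3-O-formate F6. A short methanolysis (KHCO3, MeOH/THF, 0 °C), which spares the more hindered aryl gallate, removes the formate and comes back to the route at 16.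

The third is step 7. The free ortho phenol can tie the ketone up as a cyclic hemiketal, which slows the reduction or, under the acidic formate medium, lets C3 scramble through the enol ether. The fallback sets out from 14 and replaces catalyst control by substrate control. TBSOTf and 2,6-lutidine in CH2Cl2 give the bis(tert-butyldimethylsilyl) ether F3, in which neither hydroxyl can add to the ketone. LiBH(s-Bu)3 in THF at −78 °C then reduces the ketone under Felkin–Anh control (hydride anti to the silyloxy group) to the syn-(1S,2S) alcohol F4. HF·pyridine in THF removes both silyl groups and comes back to the route at 15.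

**Further compounds**
F1 | step 6 | racemic 6-{3-[2,4-bis(benzyloxy)-6-hydroxyphenyl]-2-hydroxypropanoyl}-2,2-diphenyl-1,3-benzodioxol-4-yl 3,4,5-tris(benzyloxy)benzoate | O=C(C(O)Cc1c(O)cc(OCc2ccccc2)cc1OCc1ccccc1)c1cc(OC(=O)c2cc(OCc3ccccc3)c(OCc3ccccc3)c(OCc3ccccc3)c2)c2OC(c3ccccc3)(c3ccccc3)Oc2c1
F2 | step 6 | 6-{(1S,2R)-3-[2,4-bis(benzyloxy)-6-hydroxyphenyl]-1,2-dihydroxypropyl}-2,2-diphenyl-1,3-benzodioxol-4-yl 3,4,5-tris(benzyloxy)benzoate (anti diol) | O[C@H]([C@H](O)Cc1c(O)cc(OCc2ccccc2)cc1OCc1ccccc1)c1cc(OC(=O)c2cc(OCc3ccccc3)c(OCc3ccccc3)c(OCc3ccccc3)c2)c2OC(c3ccccc3)(c3ccccc3)Oc2c1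
F3 | step 7 | bis(tert-butyldimethylsilyl) ether of 14 (phenol and C3 hydroxyl), 2S | O=C([C@@H](O[Si](C)(C)C(C)(C)C)Cc1c(O[Si](C)(C)C(C)(C)C)cc(OCc2ccccc2)cc1OCc1ccccc1)c1cc(OC(=O)c2cc(OCc3ccccc3)c(OCc3ccccc3)c(OCc3ccccc3)c2)c2OC(c3ccccc3)(c3ccccc3)Oc2c1
F4 | step 7 | bis(tert-butyldimethylsilyl) ether of 15 (phenol and C3 hydroxyl), syn-(1S,2S) | O[C@H]([C@@H](O[Si](C)(C)C(C)(C)C)Cc1c(O[Si](C)(C)C(C)(C)C)cc(OCc2ccccc2)cc1OCc1ccccc1)c1cc(OC(=O)c2cc(OCc3ccccc3)c(OCc3ccccc3)c(OCc3ccccc3)c2)c2OC(c3ccccc3)(c3ccccc3)Oc2c1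
F5 | step 8 | cyclic orthoformate of 15, 2-ethoxy-1,3-dioxolane, (4S,5S), mixture at the orthoester carbon | CCOC1O[C@@H](c2cc(OC(=O)c3cc(OCc4ccccc4)c(OCc4ccccc4)c(OCc4ccccc4)c3)c3OC(c4ccccc4)(c4ccccc4)Oc3c2)[C@H](Cc2c(O)cc(OCc3ccccc3)cc2OCc2ccccc2)O1
F6 | step 8 | 3-O-formate of 16, (2R,3S) | O=C(Oc1cc([C@H]2Oc3cc(OCc4ccccc4)cc(OCc4ccccc4)c3C[C@@H]2OC=O)cc2OC(c3ccccc3)(c3ccccc3)Oc12)c1cc(OCc2ccccc2)c(OCc2ccccc2)c(OCc2ccccc2)c1
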